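**Retrosynthetic overview**
1. Last disconnection: the exocyclic amidine C–N bond between the 2-amino group of the imidazole (ring A) and C4 of N-methylimidazolidinetrione (ring B, bought preformed), made by silyl-mediated condensation.
2. Key disconnection: the C4(ring A)–CH(OH)Ar bond, made by a catalytic enantioselective hydroxyalkylation of the C4–H aminoimidazole with 4-methoxybenzaldehyde; this sets the only stereocentre, (R).
3. Ring A: N-methylpyrimidin-2-amine plus a bromomethyl 4-methoxybenzyl ketone give an imidazo[1,2-a]pyrimidinium salt, and hydrazine then excises the pyrimidine carbons.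
4. The bromomethyl ketone comes from (4-methoxyphenyl)acetyl chloride by one-carbon homologation through its diazoketone.
5. Ring order: ring A is the only ring built (step 2); ring B and both anisole rings are bought intact.

Assumption: the SMILES descriptor corresponds to (R) at the carbinol carbon (O > imidazolyl C > aryl C > H), and the four compounds marked as starting materials are catalogue items.
Catalyst SQ: the quinine- or quinidine-derived 9-epi squaramide 3-{[3,5-bis(trifluoromethyl)phenyl]amino}-4-[(6′-methoxycinchonan-9-yl)amino]cyclobut-3-ene-1,2-dione, used at 10 mol % in the key hydroxyalkylation (CH2Cl2/PhMe 1:1, 0.5 M), the pseudoenantiomer that gives the (R)-carbinol being chosen by trial.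
Stoichiometry: the aldehyde in the hydroxyalkylation and the trione in the final condensation are each used in 1.5-fold excess; the excess is recovered or washed out unchanged.

**Step 1**
Reactants: 1 (4-methoxyphenyl)acetyl chloride
Product: 3 1-bromo-3-(4-methoxyphenyl)propan-2-one, via diazoketone 2 (not isolated)
Conditions: TMSCHN2 (2 equiv), MeCN/THF, 0 °C to 23 °C; then 48% aq. HBr, 0 °C
Reagents that add atoms: (trimethylsilyl)diazomethane, C[Si](C)(C)C=[N+]=[N-]; hydrogen bromide, Br
Why: The acid chloride acylates the diazo carbon (Arndt–Eistert-type diazoketone formation, silyl group lost to chloride), and HBr then protonates the diazo carbon and bromide displaces N2, a standard route to bromomethyl ketones that leaves the anisole untouched.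

**Step 2**
Reactants: 3 1-bromo-3-(4-methoxyphenyl)propan-2-one; 4 N-methylpyrimidin-2-amine
Product: 6 5-(4-methoxybenzyl)-1-methyl-1H-imidazol-2-amine, via imidazo[1,2-a]pyrimidin-1-ium bromide 5 (not isolated)
Conditions: MeCN, 130 °C (sealed tube), 45 min; then N2H4·H2O (7 equiv), 100 °C, 15 min
Reagents that add atoms: none
Why: The ring nitrogen of 4 is alkylated by the bromomethyl group and the exocyclic N-methylamino group cyclodehydrates onto the ketone (Chichibabin-type imidazo[1,2-a]pyrimidine annulation), which places N-methyl next to the benzyl-bearing carbon; hydrazine then excises the three pyrimidine carbons as pyrazole (pyrimidinium hydrazinolysis) and unmasks the 2-amino group.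

**Step 3**
Reactants: 6 5-(4-methoxybenzyl)-1-methyl-1H-imidazol-2-amine; 7 4-methoxybenzaldehyde
Product: 8 (R)-[2-amino-5-(4-methoxybenzyl)-1-methyl-1H-imidazol-4-yl](4-methoxyphenyl)methanol
Conditions: SQ (cat.), CH2Cl2/PhMe, −20 °C, 72 h; chromatography on Et3N-deactivated silica
Reagents that add atoms: none
Why: Proposed new method: an organocatalytic enantioselective Friedel–Crafts-type hydroxyalkylation of a 2-aminoimidazole by an aryl aldehyde, a pure addition in which every atom of both partners ends up in the product. Compound 6 is a cyclic ene-guanidine whose only free ring carbon, C4, is the enamine β-carbon. The squaramide N–H pair binds and activates the aldehyde C=O, while the quinuclidine nitrogen hydrogen-bonds the 2-NH2/N3 amidine edge of 6; this raises C4 nucleophilicity, holds both partners in the chiral pocket so that C4 adds to the Si face of the aldehyde (giving the (R)-carbinol), and relays the C4 proton to oxygen to re-aromatise. Apolar solvent, low temperature and only a modest excess of aldehyde suppress the uncatalysed background, hemiaminal formation at the 2-amino group and ionisation of the product. The closest known reactions are the uncatalysed, racemic hydroxyalkylation of 2-aminoimidazoles by aldehydes in protic media, and cinchona squaramide- or thiourea-catalysed Friedel–Crafts hydroxyalkylations of aminopyrazoles, indoles and naphthols with activated carbonyls and Henry reactions of aryl aldehydes.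

**Step 4**
Reactants: 8 (R)-[2-amino-5-(4-methoxybenzyl)-1-methyl-1H-imidazol-4-yl](4-methoxyphenyl)methanol; 9 1-methylimidazolidine-2,4,5-trione
Product: 13 4-({4-[(R)-hydroxy(4-methoxyphenyl)methyl]-5-(4-methoxybenzyl)-1-methyl-1H-imidazol-2-yl}amino)-1-methyl-1H-imidazole-2,5-dione, via O-silyl imidate 10 (not isolated), via TMS ether 11 (not isolated), via O-TMS target 12 (not isolated)
Conditions: BSA (4 equiv), MeCN/PhMe, 23 °C, 1 h, then 80 °C, 12 h; then MeOH, aq. NaH2PO4/Na2HPO4 (pH 7), 23 °C
Reagents that add atoms: none
Why: This is the silyl-mediated amidine-forming condensation used in naamidine-type end-games: N,O-bis(trimethylsilyl)acetamide (BSA) converts the N–H lactam of 9 into O-silyl imidate 10 and masks the carbinol as TMS ether 11, the 2-amino group adds to the imidate carbon (the carbonyl remote from N-methyl) and expels silanolate, and buffered work-up frees the alcohol without touching the stereocentre.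

**Compound list**
1 | (4-methoxyphenyl)acetyl chloride | COc1ccc(CC(Cl)=O)cc1 | starting material
2 | 1-diazo-3-(4-methoxyphenyl)propan-2-one | COc1ccc(CC(=O)C=[N+]=[N-])cc1 | intermediate (not isolated)
3 | 1-bromo-3-(4-methoxyphenyl)propan-2-one | COc1ccc(CC(=O)CBr)cc1 | intermediate
4 | N-methylpyrimidin-2-amine | CNc1ncccn1 | starting material
5 | 2-(4-methoxybenzyl)-1-methylimidazo[1,2-a]pyrimidin-1-ium bromide | COc1ccc(Cc2cn3cccnc3[n+]2C)cc1.[Br-] | intermediate (not isolated)
6 | 5-(4-methoxybenzyl)-1-methyl-1H-imidazol-2-amine | COc1ccc(Cc2cnc(N)n2C)cc1 | intermediate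
7 | 4-methoxybenzaldehyde | COc1ccc(C=O)cc1 | starting material
8 | (R)-[2-amino-5-(4-methoxybenzyl)-1-methyl-1H-imidazol-4-yl](4-methoxyphenyl)methanol | COc1ccc(Cc2c([C@H](O)c3ccc(OC)cc3)nc(N)n2C)cc1 | intermediate
9 | 1-methylimidazolidine-2,4,5-trione (1-methylparabanic acid) | CN1C(=O)NC(=O)C1=O | starting material
10 | 1-methyl-4-[(trimethylsilyl)oxy]-1H-imidazole-2,5-dione | CN1C(=O)N=C(O[Si](C)(C)C)C1=O | intermediate (not isolated)
11 | 5-(4-methoxybenzyl)-4-{(R)-(4-methoxyphenyl)[(trimethylsilyl)oxy]methyl}-1-methyl-1H-imidazol-2-amine | COc1ccc(Cc2c([C@H](O[Si](C)(C)C)c3ccc(OC)cc3)nc(N)n2C)cc1 | intermediate (not isolated)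
12 | 4-[(5-(4-methoxybenzyl)-4-{(R)-(4-methoxyphenyl)[(trimethylsilyl)oxy]methyl}-1-methyl-1H-imidazol-2-yl)amino]-1-methyl-1H-imidazole-2,5-dione | COc1ccc(Cc2c([C@H](O[Si](C)(C)C)c3ccc(OC)cc3)nc(NC3=NC(=O)N(C)C3=O)n2C)cc1 | intermediate (not isolated)
13 | 4-({4-[(R)-hydroxy(4-methoxyphenyl)methyl]-5-(4-methoxybenzyl)-1-methyl-1H-imidazol-2-yl}amino)-1-methyl-1H-imidazole-2,5-dione | COc1ccc(Cc2c([C@H](O)c3ccc(OC)cc3)nc(NC3=NC(=O)N(C)C3=O)n2C)cc1 | target

**Step count and risks**
Total step count: 4. Longest linear sequence: 4 steps (1 → 3 → 6 → 8 → 13).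

Most likely to fail, first: step 3 (the proposed new step). The electron-rich aldehyde is a weak electrophile, and basic 6 may occupy the squaramide itself. The doubly activated carbinol can lose ee by retro-addition or ionisation, or go on to a bis(imidazolyl)methane; reversible hemiaminal formation at the 2-amino group is a non-productive resting state. The facial sense must be checked on the first run. The fallback uses known chemistry, sets out from 6 (with 7) and comes back at 8. Compounds 6 and 7 are combined without catalyst in MeOH/H2O at 40 °C, the known uncatalysed hydroxyalkylation of 2-aminoimidazoles, to give the racemic carbinol (RS)-[2-amino-5-(4-methoxybenzyl)-1-methyl-1H-imidazol-4-yl](4-methoxyphenyl)methanol F1. This is oxidised with MnO2 in CH2Cl2 at 23 °C to the ketone [2-amino-5-(4-methoxybenzyl)-1-methyl-1H-imidazol-4-yl](4-methoxyphenyl)methanone F2. The ketone is reduced with the (S)-methyl-CBS catalyst, (S)-1-methyl-3,3-diphenyltetrahydro-1H,3H-pyrrolo[1,2-c][1,3,2]oxazaborole, and BH3·SMe2 (one extra equivalent for the amidine nitrogen) in THF at −20 °C to give 8. The (S)-catalyst is expected to give (R) if the flanked aminoimidazolyl group acts as the large substituent, and the (R)-catalyst is used otherwise; ee is raised by recrystallisation.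

Second: step 4. At 80 °C in the presence of silylating agents the TMS ether 11 of the doubly activated carbinol may ionise, which would racemise or destroy the stereocentre before the amidine is formed. The fallback sets out from 8 and comes back at 13. Compound 8 is silylated with TBSCl and imidazole in DMF at 23 °C to give the robust ether 4-{(R)-[(tert-butyldimethylsilyl)oxy](4-methoxyphenyl)methyl}-5-(4-methoxybenzyl)-1-methyl-1H-imidazol-2-amine F3. This is condensed with 9 and BSA (through 10) in MeCN/PhMe at 80 °C to give 4-[(4-{(R)-[(tert-butyldimethylsilyl)oxy](4-methoxyphenyl)methyl}-5-(4-methoxybenzyl)-1-methyl-1H-imidazol-2-yl)amino]-1-methyl-1H-imidazole-2,5-dione F4. The silyl ether is then removed with TBAF/AcOH in THF at 0 °C, now on the less electron-rich, acylamidine-substituted imidazole, to give 13.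

Third: step 2. If hydrazine meets material that has not fully cyclodehydrated to 5, a Dimroth-type rearrangement can move the methyl group to the exocyclic nitrogen; self-condensation of the enolisable bromoketone is a second loss. The fallback sets out from 3 and comes back at 6. Compound 3 is condensed with pyrimidin-2-amine (NaHCO3, EtOH, 80 °C) and the neutral bicycle 2-(4-methoxybenzyl)imidazo[1,2-a]pyrimidine F5 is isolated. It is methylated at N1 with MeI in MeCN at 60 °C to give 2-(4-methoxybenzyl)-1-methylimidazo[1,2-a]pyrimidin-1-ium iodide F6. This fully aromatised salt is cleaved with N2H4·H2O in EtOH at 80 °C to give 6.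

**Further compounds**
F1 | step 3 | (RS)-[2-amino-5-(4-methoxybenzyl)-1-methyl-1H-imidazol-4-yl](4-methoxyphenyl)methanol | COc1ccc(Cc2c(C(O)c3ccc(OC)cc3)nc(N)n2C)cc1
F2 | step 3 | [2-amino-5-(4-methoxybenzyl)-1-methyl-1H-imidazol-4-yl](4-methoxyphenyl)methanone | COc1ccc(Cc2c(C(=O)c3ccc(OC)cc3)nc(N)n2C)cc1
F3 | step 4 | 4-{(R)-[(tert-butyldimethylsilyl)oxy](4-methoxyphenyl)methyl}-5-(4-methoxybenzyl)-1-methyl-1H-imidazol-2-amine | COc1ccc(Cc2c([C@H](O[Si](C)(C)C(C)(C)C)c3ccc(OC)cc3)nc(N)n2C)cc1
F4 | step 4 | 4-[(4-{(R)-[(tert-butyldimethylsilyl)oxy](4-methoxyphenyl)methyl}-5-(4-methoxybenzyl)-1-methyl-1H-imidazol-2-yl)amino]-1-methyl-1H-imidazole-2,5-dione | COc1ccc(Cc2c([C@H](O[Si](C)(C)C(C)(C)C)c3ccc(OC)cc3)nc(NC3=NC(=O)N(C)C3=O)n2C)cc1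
F5 | step 2 | 2-(4-methoxybenzyl)imidazo[1,2-a]pyrimidine | COc1ccc(Cc2cn3cccnc3n2)cc1
F6 | step 2 | 2-(4-methoxybenzyl)-1-methylimidazo[1,2-a]pyrimidin-1-ium iodide | COc1ccc(Cc2cn3cccnc3[n+]2C)cc1.[I-]
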